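The earlier runs and the new flask are calculated with made-up constants, and the scatter is random.

The constants of this flask are not to hand, so you work from two earlier runs, beta and alpha, whose recipes differ in the loading of racemization catalyst.

| flask | left-handed substrate | right-handed substrate | gas | free catalyst | racemization catalyst | remark | time |
|---|---|---|---|---|---|---|---|
| beta | 0.50 M | 0.50 M | 34 mM (held) | 10 mol% | 0.05 mol% | run made earlier |  |
| alpha | 0.50 M | 0.50 M | 34 mM (held) | 10 mol% | 0.2 mol% | run made earlier |  |
| flask | 0.50 M | 0.50 M | 34 mM (held) | 10 mol% | 0.1 mol% |  | 2.0 h |

| run | time / min | left-handed product / % | right-handed product / % |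
|---|---|---|---|
| beta | 5.00 | 64.2 | 29.2 |
| beta | 15.0 | 67.9 | 31.8 |
| beta | 25.0 | 69.0 | 31.3 |
| beta | 40.0 | 68.8 | 31.0 |
| beta | 60.0 | 68.7 | 30.5 |
| beta | 80.0 | 69.6 | 30.9 |
| alpha | 12.0 | 70.0 | 30.5 |
| alpha | 25.0 | 70.2 | 30.3 |
| alpha | 40.0 | 70.5 | 31.1 |
| alpha | 50.0 | 68.7 | 30.7 |
| alpha | 60.0 | 70.1 | 29.6 |
| alpha | 80.0 | 70.3 | 30.1 |

(standard deviation of a reading: 0.5 percentage points)

1. amount of left-handed product at 2.0 h, in percent of the left-handed substrate and right-handed substrate together charged
2. amount of right-handed product at 2.0 h, in percent of the left-handed substrate and right-handed substrate together charged

- free catalyst is single-handed; left-handed substrate and right-handed substrate are mirror images of each other, charged as a racemate, each of them at the stated concentration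
- at the start none of the gas is in solution

Beta's products add up to 100% at 25.0 min, so expect your flask to hold products and no substrate at 2.0 h; leave the racemization loading as charged, since at 25.0 min left-handed product read 70.2% in alpha, with the higher loading, against 69.0% in beta.

From that reading on, left-handed product averages 69.0% in beta, and alpha averages 70.0%. Treat the small thing as a correction and assume it falls as one over the loading. Alpha's shortfall is then the gap between these means divided by 3.00, or 0.31 percentage points, which puts the limit of this dynamic kinetic resolution at 70.3%. At 0.1 mol%, the points of left-handed product below that limit come to 0.63 points. My reckoning therefore gives 69.7% left-handed and 30.3% right-handed product.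

The forecast says 69.6% and 30.5%, its right-handed figure standing 0.15 points above mine, and calls this a dynamic kinetic resolution “close to its fast-racemization limit”.

The flask gives 69.5% and 30.5%.

    left-handed substrate + racemization catalyst ⇌ right-handed substrate + racemization catalyst, rate k1*[racemization catalyst]*[left-handed substrate] forward; the back reaction follows from the equilibrium constant (k = 14000 /M/min)
    gas ⇌ reagent, rate k2*(csat - [reagent]) (kL = 8.60 /min)
    racemization catalyst → spent catalyst (k = 0.0470 /min)
    reagent + free catalyst + left-handed substrate → free catalyst + left-handed product (k = 1300 /M²/min)
    reagent + free catalyst + right-handed substrate → free catalyst + right-handed product (k = 550 /M²/min)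

That left-handed value stands 0.80 points under the limit read from the runs, against the reckoned 0.63 points. The neighbouring flask carries 0.17 mol% of racemization catalyst, so the shortfall scales to 0.37 points and the reckoning gives 69.9% left-handed product. That neighbouring flask gives 69.8% left-handed and 30.2% right-handed product.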